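**Remark on the chemistry:** the SMILES defines the cis-(5S,8R) isomer, with the C5 side chain and the C8 methoxy group on the same face of the saturated ring. Compounds 1, 2 and 5 are taken as catalogue compounds.

## Direct plan and its weak points

A direct plan would build the carbocycle first from an acyclic chiral chain. It would take an allylic alcohol A1 through a Carroll rearrangement and hydrogenation to keto ester A2, close the six-membered carbocycle by a Claisen condensation to diketone A3, elaborate this to the fused 4-pyranone A4, and finish with a ring-oxygen-to-N–OMe exchange.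

- **Thermal Carroll rearrangement (A1 to A2):** C5 would rest entirely on chirality transfer through one chair transition state at 140–170 °C. The substrate is a β-hydroxy-α-methoxy ester that can eliminate, and it would first need a selective mono-O-methylation of a diol.
- **Long run-up to A2:** about nine linear steps of chain building, redox changes and protecting-group moves would pass before any ring exists.
- **Base and nucleophile steps after C8 is set:** in the Claisen closure to A3, the dianion acylation and the ring-opening exchange on A4, C8 would sit α to an ester or ketone, so it could epimerise or lose MeOH.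

## Retrosynthetic overview of the new route

- The saturated ring C5–C6–C7–C8, fused at C4a/C8a and carrying the cis-1,4 pair C5-alkyl/C8-OMe, is read as a reduced benzo ring. One enantioselective all-cis hydrogenation of the carbocycle of the aromatic quinoline 8 would add H to C5, C6, C7 and C8 from one face and set both stereocentres as a group.
- Quinoline 8 would come from 4-quinolone 7. The pyridine ring (N1–C2 and C4–C4a bonds) is closed first, by a Conrad–Limpach reaction onto a purchased benzene ring; the carbocycle is never closed, only dearomatised.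
- The side chain would be attached by a B-alkyl Suzuki coupling. The N–OMe group would be installed last by N-oxidation, O-debenzylation and O-methylation.
- No chirality transfer and no chiral-pool chain are needed, and the stereocentres never sit α to a carbonyl group under strong base.

Key step: step 4

## Route

Step 1
Reactants: 1 pent-4-en-1-ylbenzene (5-phenyl-1-pentene); 2 5-bromo-2-methoxyaniline
Product: 4 2-methoxy-5-(5-phenylpentyl)aniline, via B-(5-phenylpentyl)-9-BBN 3 (not isolated)
Conditions: 9-BBN, THF, 0 °C→rt; then 2, Pd(dppf)Cl2 (3 mol %), 3 M aq. K3PO4, DMF, 60 °C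
Reagents that add atoms: none
Why: anti-Markovnikov hydroboration followed by B-alkyl Suzuki–Miyaura coupling should join the primary alkyl chain to the aryl bromide in the presence of the free aniline.

Step 2
Reactants: 4 2-methoxy-5-(5-phenylpentyl)aniline; 5 methyl 2-methoxy-3-oxobutanoate
Product: 7 3,8-dimethoxy-2-methyl-5-(5-phenylpentyl)quinolin-4(1H)-one, via the anilinocrotonate enamine 6 (not isolated)
Conditions: TsOH (cat.), cyclohexane, reflux, Dean–Stark; then Ph2O, 250 °C, 20 min
Reagents that add atoms: none
Why: Conrad–Limpach quinolone synthesis; the enamine can cyclise thermally only at the single free ortho carbon, which lies next to the side chain, so the 5-alkyl-8-methoxy pattern is fixed by the substrate.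

Step 3
Reactants: 7 3,8-dimethoxy-2-methyl-5-(5-phenylpentyl)quinolin-4(1H)-one
Product: 8 4-(benzyloxy)-3,8-dimethoxy-2-methyl-5-(5-phenylpentyl)quinoline
Conditions: BnBr, Ag2CO3, toluene, 80 °C, dark
Reagents that add atoms: benzyl bromide, BrCc1ccccc1
Why: silver-salt O-alkylation of a 4-quinolone; the nitrogen is flanked by the 2-methyl and 8-methoxy groups, so O-benzylation should dominate and give a true quinoline for the hydrogenation.

Step 4
Reactants: 8 4-(benzyloxy)-3,8-dimethoxy-2-methyl-5-(5-phenylpentyl)quinoline
Product: 9 (5S,8R)-4-(benzyloxy)-3,8-dimethoxy-2-methyl-5-(5-phenylpentyl)-5,6,7,8-tetrahydroquinoline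
Conditions: H2 (50 bar), [Ru(η3-methallyl)2(cod)] (5 mol %), PhTRAP (5.5 mol %; the enantiomer that gives the 5S,8R product, to be assigned in a pilot run), EtOAc/i-PrOH, 80 °C
Reagents that add atoms: none
Why: a chiral ruthenium hydride bound to the benzo ring should transfer two molecules of H2 stepwise to C5–C8 while the partly reduced ring stays on the metal, so all four hydrogens arrive from one face. The closest known reaction type is the ruthenium/trans-chelating bisphosphine hydrogenation of the carbocycle of quinolines to 5,6,7,8-tetrahydroquinolines with a new centre at C8, together with Ru–NHC carbocycle hydrogenation of fused N-heteroarenes. No ring is closed; the existing benzo ring is dearomatised into the saturated carbocycle of the target. The cis relation of C5 and C8 follows from same-face delivery, and the absolute configuration of both centres is set by the ligand's choice of arene face. The step needs reduction of the benzo ring only: the pyridine ring is fully substituted (2-Me, 3-OMe, 4-OBn) and is left alone by this catalyst type, and the two isolated phenyl rings are not fused to a coordinating heteroarene and should not be reduced. The homogeneous, neutral conditions should leave the benzyl ether and the new pyridylic C8–OMe bond unhydrogenolysed.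

Step 5
Reactants: 9 (5S,8R)-4-(benzyloxy)-3,8-dimethoxy-2-methyl-5-(5-phenylpentyl)-5,6,7,8-tetrahydroquinoline
Product: 10 (5S,8R)-4-(benzyloxy)-3,8-dimethoxy-2-methyl-5-(5-phenylpentyl)-5,6,7,8-tetrahydroquinoline 1-oxide
Conditions: mCPBA, CH2Cl2, 0 °C→rt
Reagents that add atoms: mCPBA, OOC(=O)c1cccc(Cl)c1
Why: peracid N-oxidation of an electron-rich 2,6-dialkylpyridine; no other oxidisable group is present and neither stereocentre is touched.

Step 6
Reactants: 10 (5S,8R)-4-(benzyloxy)-3,8-dimethoxy-2-methyl-5-(5-phenylpentyl)-5,6,7,8-tetrahydroquinoline 1-oxide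
Product: 11 (5S,8R)-1-hydroxy-3,8-dimethoxy-2-methyl-5-(5-phenylpentyl)-5,6,7,8-tetrahydroquinolin-4(1H)-one
Conditions: H2 (1 atm), 10% Pd/C, MeOH, rt, stopped after uptake of one equivalent
Reagents that add atoms: none
Why: hydrogenolysis of a 4-benzyloxypyridine N-oxide is the classical entry to the 1-hydroxy-4-pyridone tautomer; the O-benzyl bond should cleave faster than the N–O bond or the pyridylic methyl ether.

Step 7
Reactants: 11 (5S,8R)-1-hydroxy-3,8-dimethoxy-2-methyl-5-(5-phenylpentyl)-5,6,7,8-tetrahydroquinolin-4(1H)-one
Product: 12 Waltherione H, (5S,8R)-1,3,8-trimethoxy-2-methyl-5-(5-phenylpentyl)-5,6,7,8-tetrahydroquinolin-4(1H)-one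
Conditions: MeI, K2CO3, acetone, rt
Reagents that add atoms: iodomethane, CI
Why: Williamson-type O-methylation of a cyclic N-hydroxy vinylogous amide should occur at the hydroxamate-like N–O oxygen; the mild carbonate base should not epimerise C8, which is only vinylogously activated.

## Compound list

1 | pent-4-en-1-ylbenzene | C=CCCCc1ccccc1 | starting material
2 | 5-bromo-2-methoxyaniline | COc1ccc(Br)cc1N | starting material
3 | 9-(5-phenylpentyl)-9-borabicyclo[3.3.1]nonane | c1ccccc1CCCCCB1C2CCCC1CCC2 | intermediate
4 | 2-methoxy-5-(5-phenylpentyl)aniline | COc1ccc(CCCCCc2ccccc2)cc1N | intermediate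
5 | methyl 2-methoxy-3-oxobutanoate | COC(C(C)=O)C(=O)OC | starting material
6 | methyl (2E)-2-methoxy-3-{[2-methoxy-5-(5-phenylpentyl)phenyl]amino}but-2-enoate | COC(=O)/C(OC)=C(/C)Nc1cc(CCCCCc2ccccc2)ccc1OC | intermediate
7 | 3,8-dimethoxy-2-methyl-5-(5-phenylpentyl)quinolin-4(1H)-one | COc1c(C)[nH]c2c(OC)ccc(CCCCCc3ccccc3)c2c1=O | intermediate
8 | 4-(benzyloxy)-3,8-dimethoxy-2-methyl-5-(5-phenylpentyl)quinoline | COc1c(C)nc2c(OC)ccc(CCCCCc3ccccc3)c2c1OCc1ccccc1 | intermediate
9 | (5S,8R)-4-(benzyloxy)-3,8-dimethoxy-2-methyl-5-(5-phenylpentyl)-5,6,7,8-tetrahydroquinoline | COc1c(C)nc2c(c1OCc1ccccc1)[C@@H](CCCCCc1ccccc1)CC[C@H]2OC | intermediate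
10 | (5S,8R)-4-(benzyloxy)-3,8-dimethoxy-2-methyl-5-(5-phenylpentyl)-5,6,7,8-tetrahydroquinoline 1-oxide | COc1c(C)[n+]([O-])c2c(c1OCc1ccccc1)[C@@H](CCCCCc1ccccc1)CC[C@H]2OC | intermediate
11 | (5S,8R)-1-hydroxy-3,8-dimethoxy-2-methyl-5-(5-phenylpentyl)-5,6,7,8-tetrahydroquinolin-4(1H)-one | COc1c(C)n(O)c2c(c1=O)[C@@H](CCCCCc1ccccc1)CC[C@H]2OC | intermediate
12 | Waltherione H | COc1c(C)n(OC)c2c(c1=O)[C@@H](CCCCCc1ccccc1)CC[C@H]2OC | target

## Step count and risk

Total steps: 7. Longest linear sequence: 7.

**Step 4 (key hydrogenation).** The ligand may discriminate poorly between the two faces of the 5,8-disubstituted benzo ring, or some material may lose the cis relation through decomplexation of a partly reduced ring. Fallback: from 8, the same hydrogenation would be run with racemic ligand to give racemic cis material, that is 9 together with its enantiomer (5R,8S)-4-(benzyloxy)-3,8-dimethoxy-2-methyl-5-(5-phenylpentyl)-5,6,7,8-tetrahydroquinoline F1. The enantiomers would be separated by preparative chromatography on a chiral stationary phase, and the route is rejoined at 9.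

**Step 2 (Conrad–Limpach cyclisation).** Ring closure at the ortho carbon next to the side chain may be slow at 250 °C, and the α-methoxy enamine may decompose first. Fallback: from 4, a Sugasawa ortho-acylation (BCl3, AlCl3, methoxyacetonitrile, then aq. HCl) would give 1-[2-amino-3-methoxy-6-(5-phenylpentyl)phenyl]-2-methoxyethan-1-one F2. Acetylation (Ac2O, pyridine) would give N-[2-methoxy-6-(methoxyacetyl)-5-(5-phenylpentyl)phenyl]acetamide F3. A Camps cyclisation (t-BuOK, t-BuOH, 80 °C), in which the ketone enolate attacks the amide carbonyl, would close the ring at low temperature and rejoin the route at 7.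

**Step 6 (hydrogenolysis).** The N–O bond may be cleaved along with the benzyl ether, or the pyridylic C8–OMe bond may be hydrogenolysed. Fallback: from 10, the N-oxide oxygen would be methylated first (MeOTf, CH2Cl2, 0 °C) to give (5S,8R)-4-(benzyloxy)-1,3,8-trimethoxy-2-methyl-5-(5-phenylpentyl)-5,6,7,8-tetrahydroquinolin-1-ium triflate F4. The activated O-benzyl group would then be removed by SN2 attack of bromide (Bu4NBr, MeCN, 40 °C), which should strike the benzylic carbon faster than the N–OMe methyl. This reaches 12 directly without hydrogen and without the ambident methylation of step 7.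

## Further compounds

F1 | step 4 | (5R,8S)-4-(benzyloxy)-3,8-dimethoxy-2-methyl-5-(5-phenylpentyl)-5,6,7,8-tetrahydroquinoline | COc1c(C)nc2c(c1OCc1ccccc1)[C@H](CCCCCc1ccccc1)CC[C@@H]2OC
F2 | step 2 | 1-[2-amino-3-methoxy-6-(5-phenylpentyl)phenyl]-2-methoxyethan-1-one | COCC(=O)c1c(N)c(OC)ccc1CCCCCc1ccccc1
F3 | step 2 | N-[2-methoxy-6-(methoxyacetyl)-5-(5-phenylpentyl)phenyl]acetamide | COCC(=O)c1c(NC(C)=O)c(OC)ccc1CCCCCc1ccccc1
F4 | step 6 | (5S,8R)-4-(benzyloxy)-1,3,8-trimethoxy-2-methyl-5-(5-phenylpentyl)-5,6,7,8-tetrahydroquinolin-1-ium trifluoromethanesulfonate | COc1c(C)[n+](OC)c2c(c1OCc1ccccc1)[C@@H](CCCCCc1ccccc1)CC[C@H]2OC.[O-]S(=O)(=O)C(F)(F)F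
A1 | direct plan | methyl (2R,3S,4E)-3-hydroxy-2-methoxy-10-phenyldec-4-enoate | COC(=O)[C@H](OC)[C@@H](O)/C=C/CCCCCc1ccccc1
A2 | direct plan | methyl (2R,5S)-2,8-dimethoxy-7-oxo-5-(5-phenylpentyl)octanoate | COC(=O)[C@H](OC)CC[C@H](CCCCCc1ccccc1)CC(=O)COC
A3 | direct plan | (3S,6R)-6-methoxy-2-(2-methoxyacetyl)-3-(5-phenylpentyl)cyclohexan-1-one, ring-enol form | COCC(=O)C1=C(O)[C@H](OC)CC[C@@H]1CCCCCc1ccccc1
A4 | direct plan | (5S,8R)-3,8-dimethoxy-2-methyl-5-(5-phenylpentyl)-5,6,7,8-tetrahydro-4H-chromen-4-one | COc1c(C)oc2c(c1=O)[C@@H](CCCCCc1ccccc1)CC[C@H]2OC
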